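## Retrosynthetic overview

1. Ring A is the cyclohexenone (C1 ketone, C2 vinylic CH, C3 bearing CH3, C4 carbinol, C5 bearing the geranylgeranyl chain, C6 CH2). It is closed last, at C1–C2, by iodine–lithium exchange on a (Z)-iodoalkene and attack of the alkenyllithium on a γ-lactone carbonyl, which unveils the enone and the free C4 hydroxyl in the same operation.
2. Enabling feature: the C1 ketone and the C4 hydroxyl are 1,4-related across ring A, so O4 and C1 can be tied into a temporary γ-butyrolactone (ring B: O4, C1, C6, C5, C4), and the Z C2=C3 double bond holds C2 over the lactone carbonyl.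
3. Ring B comes from a 1,4-diol by oxidative lactonisation; the diol comes from hydroboration of a terminal vinyl group (C6=C1).
4. The C4–C5 bond and both stereocentres come from an anti-selective, chiral phosphoric acid-catalysed allylboration of (Z)-3-iodo-2-methylprop-2-enal (C2, C3, CH3, C4) with an (E)-γ-geranylgeranyl allylboronate (C1, C6, C5 and the chain).
5. The aldehyde comes from propargyl alcohol (anti-carbomagnesiation/iodination, oxidation); the boronate from geranylgeraniol (bromide, ethynylation, alkyne hydroboration, Matteson homologation). Ring order: ring B (step 9), then ring A (step 10, which opens ring B).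

Key step: step 10

Remarks on the chemistry:
- GG = geranylgeranyl = (2E,6E,10E)-3,7,11,15-tetramethylhexadeca-2,6,10,14-tetraen-1-yl. The target is the cis isomer (OH and GG on the same face), (4R,5R).
- Assumption: the (R)-enantiomer of the phosphoric acid TRIP delivers the allyl group to the Re face of aldehyde 4, as it does with aryl and alkenyl aldehydes; if the sense is the opposite, the (S)-acid is used and nothing else changes.

## Route

Step 1
Reactants: 1 prop-2-yn-1-ol (propargyl alcohol)
Product: 3 (Z)-3-iodo-2-methylprop-2-en-1-ol, via alkenylmagnesium alkoxide 2 (not isolated)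
Conditions: MeMgBr (2.5 equiv), CuI (10 mol %), THF, −10 °C to rt; then I2, −10 °C; aq NH4Cl
Reagents that add atoms: methylmagnesium bromide, C[Mg]Br; iodine, II
Why: Copper-catalysed anti-carbomagnesiation of the magnesium propargylic alkoxide (Duboudin–Jousseaume carbometalation) puts the methyl on the internal carbon and magnesium on the terminal carbon cis to the CH2O group through a five-membered chelate, and iodinolysis with retention should give the Z iodide.

Step 2
Reactants: 3 (Z)-3-iodo-2-methylprop-2-en-1-ol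
Product: 4 (Z)-3-iodo-2-methylprop-2-enal
Conditions: activated MnO2 (excess), CH2Cl2, rt, dark; filtered and used at once
Reagents that add atoms: none
Why: Allylic alcohol oxidation with MnO2 is neutral and heterogeneous, so the sensitive Z β-iodo enal should form without isomerisation of the double bond.

Step 3
Reactants: 5 (2E,6E,10E)-geranylgeraniol
Product: 6 (2E,6E,10E)-geranylgeranyl bromide
Conditions: PBr3 (0.4 equiv), Et2O, −10 to 0 °C; used crude
Reagents that add atoms: phosphorus tribromide, BrP(Br)Br
Why: SN2 bromination of a primary allylic alcohol with PBr3 at low temperature is standard for polyprenols and should keep the 2E geometry without allylic transposition.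

Step 4
Reactants: 6 (2E,6E,10E)-geranylgeranyl bromide
Product: 7 (4E,8E,12E)-5,9,13,17-tetramethyloctadeca-4,8,12,16-tetraen-1-yne
Conditions: ethynylmagnesium bromide (2 equiv), CuCl (10 mol %), THF, 0 to 45 °C
Reagents that add atoms: ethynylmagnesium bromide, C#C[Mg]Br
Why: Copper-catalysed SN2 coupling of an allylic bromide with an alkynyl Grignard reagent should give the skipped 1,4-enyne at the primary carbon, as is known for geranyl and farnesyl halides.

Step 5
Reactants: 7 (4E,8E,12E)-5,9,13,17-tetramethyloctadeca-4,8,12,16-tetraen-1-yne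
Product: 8 2-[(1E,4E,8E,12E)-5,9,13,17-tetramethyloctadeca-1,4,8,12,16-pentaen-1-yl]-4,4,5,5-tetramethyl-1,3,2-dioxaborolane
Conditions: pinacolborane (1.2 equiv), Cp2Zr(H)Cl (5 mol %), Et3N (10 mol %), neat, 60 °C
Reagents that add atoms: pinacolborane, [H]B1OC(C)(C)C(C)(C)O1
Why: Zirconocene-catalysed syn-hydroboration of a terminal alkyne with pinacolborane (Pereira–Srebnik conditions) should give the (E)-alkenylboronate and leave the trisubstituted alkenes untouched.

Step 6
Reactants: 8 (E)-alkenylboronate
Product: 10 2-[(2E,5E,9E,13E)-6,10,14,18-tetramethylnonadeca-2,5,9,13,17-pentaen-1-yl]-4,4,5,5-tetramethyl-1,3,2-dioxaborolane, via boron ate complex 9 (not isolated)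
Conditions: BrCH2Cl (1.5 equiv), n-BuLi (1.4 equiv), THF, −78 °C to rt
Reagents that add atoms: bromochloromethane, ClCBr
Why: Matteson homologation: LiCH2Cl made in situ adds to boron and the alkenyl group of ate complex 9 migrates with loss of chloride, which inserts one CH2 between the alkene and boron with retention of the E geometry.

Step 7
Reactants: 4 (Z)-3-iodo-2-methylprop-2-enal; 10 (E)-γ-geranylgeranyl allylboronate
Product: 12 (1Z,3R,4R,6E,10E,14E)-4-ethenyl-1-iodo-2,7,11,15,19-pentamethylicosa-1,6,10,14,18-pentaen-3-ol, via pinacol borate ester 11 (not isolated)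
Conditions: (R)-TRIP phosphoric acid [(R)-3,3'-bis(2,4,6-triisopropylphenyl)-1,1'-binaphthyl-2,2'-diyl hydrogen phosphate] (5 mol %), 4 Å MS, toluene, −30 °C; aq NaHCO3
Reagents that add atoms: none
Why: Chiral phosphoric acid-catalysed allylboration through a closed chair (Zimmerman–Traxler) transition state: the E γ-substituent of 10 sits equatorial and gives the anti relationship of the C4 hydroxyl and the C5 side chain, while the (R)-acid, bound to a boronate oxygen and the formyl hydrogen, directs attack to the Re face of 4 and sets C4 as R and therefore C5 as R.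

Step 8
Reactants: 12 anti homoallylic alcohol
Product: 14 (3R,4R,5Z)-6-iodo-5-methyl-3-[(2E,6E,10E)-3,7,11,15-tetramethylhexadeca-2,6,10,14-tetraen-1-yl]hex-5-ene-1,4-diol, via B-alkyl-9-BBN adduct 13 (not isolated)
Conditions: 9-BBN (2.2 equiv, the excess allowing for reaction at the hydroxyl), THF, 0 °C to rt; then aq NaOH, H2O2, 0 °C
Reagents that add atoms: hydrogen peroxide, OO
Why: Anti-Markovnikov hydroboration–oxidation with the bulky 9-BBN is selective for the monosubstituted vinyl group over the trisubstituted double bonds and the iodoalkene, and the stereocentres are not involved.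

Step 9
Reactants: 14 1,4-diol
Product: 16 (4R,5R)-5-[(1Z)-1-iodoprop-1-en-2-yl]-4-[(2E,6E,10E)-3,7,11,15-tetramethylhexadeca-2,6,10,14-tetraen-1-yl]oxolan-2-one, via lactol 15 (not isolated)
Conditions: TEMPO (20 mol %), PhI(OAc)2 (2.5 equiv), CH2Cl2, rt
Reagents that add atoms: none
Why: Oxoammonium oxidation (TEMPO/PhI(OAc)2) takes the unhindered primary alcohol to the aldehyde, which closes to lactol 15 with the C4 hydroxyl and is oxidised again to the γ-lactone, a standard oxidative lactonisation of 1,4-diols that is slow at hindered secondary alcohols.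

Step 10
Reactants: 16 trans-γ-lactone (ring B)
Product: 20 (4R,5R)-4-hydroxy-3-methyl-5-[(2E,6E,10E)-3,7,11,15-tetramethylhexadeca-2,6,10,14-tetraen-1-yl]cyclohex-2-en-1-one (CNP0277821.2), via alkenyllithium 17 (not isolated), via bridged hemiketal alkoxide 18 (not isolated), via lithium alkoxide 19 (not isolated)
Conditions: t-BuLi (2.05 equiv), Et2O–pentane, 0.01 M, −100 °C, then −78 to −40 °C; AcOH in THF, −78 °C; pH 7 buffer
Reagents that add atoms: none
Why: Proposed new method: iodine–lithium exchange at the sp2 carbon C2 is expected to outrun addition of t-BuLi to the lactone, and the configurationally stable alkenyllithium 17, which the Z double bond holds cis to C4 and thus over the lactone face, adds to the carbonyl carbon C1 to give the bridged hemiketal alkoxide 18, whose C1–O4 bond then breaks with release of the bicyclic strain to leave the C4 alkoxide and the C1 ketone conjugated with C2=C3 (19, protonated on quench). The closest known reaction types are the Parham cyclisation (halogen–lithium exchange followed by intramolecular acylation of the organolithium by an ester or amide) and the SmI2-promoted intramolecular nucleophilic acyl substitution of halo esters; an alkenyllithium attacking across a γ-lactone through a 7-oxabicyclo[2.2.1]heptene hemiketal has no direct precedent. Ring A closes in the 6-exo-trig mode (the C1=O bond lies outside the forming carbocycle) and the same bond closes the transient 2,5-dihydrofuran ring of 18 in the 5-exo-trig mode, before ring B and that ring are opened together at C1–O4. No stereocentre is created in the product: C4 and C5 come unchanged from 16 (neither is acidic under the conditions), so the trans lactone maps onto the cis arrangement of OH and side chain on ring A, and the bridgehead C1 of 18 is fixed by the bicycle and lost on collapse. The step needs exchange to beat carbonyl addition, and carbonyl addition to beat α-deprotonation at C6 and intermolecular acylation, which the fast exchange of a vinylic C–I bond at −100 °C, the proximity of C2 to C1 and high dilution should secure. Because no cation or radical is formed at C1, the first double bond of the side chain, which would trap such a species in a five-membered ring, is not engaged.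

## Compound list

1 | prop-2-yn-1-ol (propargyl alcohol) | C#CCO | starting material
2 | bromomagnesium (Z)-3-(bromomagnesio)-2-methylprop-2-en-1-olate | Br[Mg]OC/C(C)=C\[Mg]Br | intermediate
3 | (Z)-3-iodo-2-methylprop-2-en-1-ol | OC/C(C)=C\I | intermediate
4 | (Z)-3-iodo-2-methylprop-2-enal | O=C/C(C)=C\I | intermediate
5 | (2E,6E,10E)-geranylgeraniol | CC(C)=CCC/C(C)=C/CC/C(C)=C/CC/C(C)=C/CO | starting material
6 | (2E,6E,10E)-geranylgeranyl bromide | CC(C)=CCC/C(C)=C/CC/C(C)=C/CC/C(C)=C/CBr | intermediate
7 | (4E,8E,12E)-5,9,13,17-tetramethyloctadeca-4,8,12,16-tetraen-1-yne | CC(C)=CCC/C(C)=C/CC/C(C)=C/CC/C(C)=C/CC#C | intermediate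
8 | 2-[(1E,4E,8E,12E)-5,9,13,17-tetramethyloctadeca-1,4,8,12,16-pentaen-1-yl]-4,4,5,5-tetramethyl-1,3,2-dioxaborolane | CC(C)=CCC/C(C)=C/CC/C(C)=C/CC/C(C)=C/C/C=C/B1OC(C)(C)C(C)(C)O1 | intermediate
9 | lithium (chloromethyl)(pinacolato)borate ate complex of 8 | CC(C)=CCC/C(C)=C/CC/C(C)=C/CC/C(C)=C/C/C=C/[B-]1(CCl)OC(C)(C)C(C)(C)O1.[Li+] | intermediate
10 | 2-[(2E,5E,9E,13E)-6,10,14,18-tetramethylnonadeca-2,5,9,13,17-pentaen-1-yl]-4,4,5,5-tetramethyl-1,3,2-dioxaborolane | CC(C)=CCC/C(C)=C/CC/C(C)=C/CC/C(C)=C/C/C=C/CB1OC(C)(C)C(C)(C)O1 | intermediate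
11 | pinacol borate ester of 12 (O–B(pin) at the C4 oxygen) | CC(C)=CCC/C(C)=C/CC/C(C)=C/CC/C(C)=C/C[C@H](C=C)[C@@H](OB1OC(C)(C)C(C)(C)O1)/C(C)=C\I | intermediate
12 | (1Z,3R,4R,6E,10E,14E)-4-ethenyl-1-iodo-2,7,11,15,19-pentamethylicosa-1,6,10,14,18-pentaen-3-ol | CC(C)=CCC/C(C)=C/CC/C(C)=C/CC/C(C)=C/C[C@H](C=C)[C@@H](O)/C(C)=C\I | intermediate
13 | B-alkyl-9-borabicyclo[3.3.1]nonane adduct of 12 (boron on the terminal carbon) | CC(C)=CCC/C(C)=C/CC/C(C)=C/CC/C(C)=C/C[C@H](CCB1C2CCCC1CCC2)[C@@H](O)/C(C)=C\I | intermediate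
14 | (3R,4R,5Z)-6-iodo-5-methyl-3-GG-hex-5-ene-1,4-diol | CC(C)=CCC/C(C)=C/CC/C(C)=C/CC/C(C)=C/C[C@H](CCO)[C@@H](O)/C(C)=C\I | intermediate
15 | (4R,5R)-5-[(1Z)-1-iodoprop-1-en-2-yl]-4-GG-oxolan-2-ol (lactol, both anomers) | CC(C)=CCC/C(C)=C/CC/C(C)=C/CC/C(C)=C/C[C@@H]1CC(O)O[C@H]1/C(C)=C\I | intermediate
16 | (4R,5R)-5-[(1Z)-1-iodoprop-1-en-2-yl]-4-GG-oxolan-2-one (trans lactone) | CC(C)=CCC/C(C)=C/CC/C(C)=C/CC/C(C)=C/C[C@@H]1CC(=O)O[C@H]1/C(C)=C\I | intermediate
17 | (Z)-alkenyllithium from 16 (lithium in place of iodine) | CC(C)=CCC/C(C)=C/CC/C(C)=C/CC/C(C)=C/C[C@@H]1CC(=O)O[C@H]1/C(C)=C\[Li] | intermediate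
18 | lithium (1S,4R,5R)-3-methyl-5-GG-7-oxabicyclo[2.2.1]hept-2-en-1-olate | CC(C)=CCC/C(C)=C/CC/C(C)=C/CC/C(C)=C/C[C@@H]1C[C@@]2([O-])C=C(C)[C@@H]1O2.[Li+] | intermediate
19 | lithium alkoxide of 20 | CC(C)=CCC/C(C)=C/CC/C(C)=C/CC/C(C)=C/C[C@@H]1CC(=O)C=C(C)[C@@H]1[O-].[Li+] | intermediate
20 | (4R,5R)-4-hydroxy-3-methyl-5-GG-cyclohex-2-en-1-one (CNP0277821.2) | CC(C)=CCC/C(C)=C/CC/C(C)=C/CC/C(C)=C/C[C@@H]1CC(=O)C=C(C)[C@@H]1O | target

## Step count and risks

Total steps: 10. Longest linear sequence: 8 (steps 3 to 10, from geranylgeraniol).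

Steps most likely to fail:

1. Step 10 (proposed new method). The exchange may be overtaken by addition of t-BuLi to the lactone carbonyl, the alkenyllithium may be quenched by proton transfer from C6, or it may react between molecules because the bridged transition state is strained. The fallback uses known chemistry, sets out from diol 14 and comes back at 20. Both hydroxyls are silylated (TESCl, imidazole, DMF) to give the bis(triethylsilyl) ether F1. Swern oxidation ((COCl)2, DMSO, then Et3N), which cleaves and oxidises a primary triethylsilyl ether in the presence of a secondary one, gives the silyloxy aldehyde F2. An intramolecular Nozaki–Hiyama–Kishi reaction (CrCl2, NiCl2 cat., DMSO–THF, high dilution) closes the same C1–C2 bond to give the cyclohexenol F3 as both C1 epimers. Dess–Martin oxidation gives the silyloxy enone F4, and HF·pyridine in THF removes the silyl group to give 20.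

2. Step 7. Facial selectivity may be poor with the α-branched β-iodo enal, anti selectivity may erode through 1,3-borotropic shift of 10, or the acid may promote Z-to-E isomerisation of the iodo enal. The fallback sets out from enyne 7 and comes back at 12. Crabbé homologation (paraformaldehyde, CuBr, i-Pr2NH, dioxane, reflux) gives the terminal allene F5. Hydroboration with bis(isopinocampheyl)borane made from (−)-α-pinene (THF, −25 °C, then warming to equilibrate to the E isomer) gives the (E)-γ-substituted allylborane F6, which is not isolated. Its reagent-controlled addition to aldehyde 4 at −78 °C (Brown–Roush allylboration, Re-face attack), followed by NaOH/H2O2 work-up, gives 12.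

3. Step 9. The allylic secondary hydroxyl at C4 may be oxidised to the enone before the lactol forms. The fallback sets out from 12 and comes back at 16. Silylation (TESOTf, 2,6-lutidine, CH2Cl2, −78 °C) gives the triethylsilyl ether F7. Hydroboration–oxidation (9-BBN; NaOH, H2O2) gives the primary alcohol F8. Oxidation to the acid (TEMPO cat., PhI(OAc)2, MeCN–H2O) gives the silyloxy acid F9. HF·pyridine in THF removes the silyl group and the γ-hydroxy acid closes to lactone 16.

## Further compounds

F1 | step 10 | bis(triethylsilyl) ether of diol 14 | CC(C)=CCC/C(C)=C/CC/C(C)=C/CC/C(C)=C/C[C@H](CCO[Si](CC)(CC)CC)[C@@H](O[Si](CC)(CC)CC)/C(C)=C\I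
F2 | step 10 | (3R,4R,5Z)-6-iodo-5-methyl-3-GG-4-(triethylsilyloxy)hex-5-enal | CC(C)=CCC/C(C)=C/CC/C(C)=C/CC/C(C)=C/C[C@H](CC=O)[C@@H](O[Si](CC)(CC)CC)/C(C)=C\I
F3 | step 10 | (4R,5R)-3-methyl-5-GG-4-(triethylsilyloxy)cyclohex-2-en-1-ol (both C1 epimers) | CC(C)=CCC/C(C)=C/CC/C(C)=C/CC/C(C)=C/C[C@@H]1CC(O)C=C(C)[C@@H]1O[Si](CC)(CC)CC
F4 | step 10 | (4R,5R)-3-methyl-5-GG-4-(triethylsilyloxy)cyclohex-2-en-1-one | CC(C)=CCC/C(C)=C/CC/C(C)=C/CC/C(C)=C/C[C@@H]1CC(=O)C=C(C)[C@@H]1O[Si](CC)(CC)CC
F5 | step 7 | (5E,9E,13E)-6,10,14,18-tetramethylnonadeca-1,2,5,9,13,17-hexaene | CC(C)=CCC/C(C)=C/CC/C(C)=C/CC/C(C)=C/CC=C=C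
F6 | step 7 | [(2E,5E,9E,13E)-6,10,14,18-tetramethylnonadeca-2,5,9,13,17-pentaen-1-yl]bis(isopinocampheyl)borane, isopinocampheyl groups from (−)-α-pinene | CC(C)=CCC/C(C)=C/CC/C(C)=C/CC/C(C)=C/C/C=C/CB([C@H]1C[C@H]2C[C@@H]([C@@H]1C)C2(C)C)[C@H]1C[C@H]2C[C@@H]([C@@H]1C)C2(C)C
F7 | step 9 | triethylsilyl ether of 12 | CC(C)=CCC/C(C)=C/CC/C(C)=C/CC/C(C)=C/C[C@H](C=C)[C@@H](O[Si](CC)(CC)CC)/C(C)=C\I
F8 | step 9 | (3R,4R,5Z)-6-iodo-5-methyl-3-GG-4-(triethylsilyloxy)hex-5-en-1-ol | CC(C)=CCC/C(C)=C/CC/C(C)=C/CC/C(C)=C/C[C@H](CCO)[C@@H](O[Si](CC)(CC)CC)/C(C)=C\I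
F9 | step 9 | (3R,4R,5Z)-6-iodo-5-methyl-3-GG-4-(triethylsilyloxy)hex-5-enoic acid | CC(C)=CCC/C(C)=C/CC/C(C)=C/CC/C(C)=C/C[C@H](CC(=O)O)[C@@H](O[Si](CC)(CC)CC)/C(C)=C\I
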